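**Assumption:** the target, 1-(5-decylpyridin-3-yl)decan-1-one, has no stereocentre and is achiral, so no enantiocontrol is needed. The one stereocentre that appears on the way (C-2 of 9 and 10) is racemic and is erased in step 5.

## Retrosynthetic overview
1. Disconnect the C(=O)–CH2 bond: 11 comes from decarboxylation of β-keto ester 9. Compound 9 comes from a crossed Claisen condensation of the non-enolisable methyl 5-decylnicotinate 4 with the lithium enolate of tert-butyl decanoate 6.
2. Disconnect the decyl chain: 4 comes from hydrogenation of alkyne 3, which comes from a Sonogashira coupling of methyl 5-bromonicotinate 1 with 1-decyne 2.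
3. Compound 6 comes from decanoyl chloride 5 and tert-butanol.
4. No ring is formed. The pyridine ring is bought in 1 with its 3,5-pattern already fixed.

## Route

Step 1
Reactants: 1 methyl 5-bromonicotinate (methyl 5-bromopyridine-3-carboxylate); 2 1-decyne (1.3 equiv)
Product: 3 methyl 5-(dec-1-yn-1-yl)nicotinate
Conditions: PdCl2(PPh3)2 (3 mol %), CuI (5 mol %), Et3N/THF 1:1 (degassed), 60 °C, 8 h
Reagents that add atoms: none
Why: This is a Sonogashira coupling in which the electron-poor 3-bromopyridine adds oxidatively to Pd(0) with ease and the copper acetylide of 2 transmetalates, while the methyl ester is inert to Et3N and no stereocentre is formed.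

Step 2
Reactants: 3 methyl 5-(dec-1-yn-1-yl)nicotinate
Product: 4 methyl 5-decylnicotinate
Conditions: H2 (1 atm), 10 % Pd/C, MeOH, rt, 12 h (3 chromatographed first to remove Cu and phosphine residues)
Reagents that add atoms: none
Why: Heterogeneous catalytic hydrogenation saturates the alkyne through the alkene to the decyl chain, and under neutral conditions at 1 atm neither the unprotonated pyridine ring nor the ester is reduced.

Step 3
Reactants: 5 decanoyl chloride
Product: 6 tert-butyl decanoate
Conditions: t-BuOH (2 equiv), pyridine (1.5 equiv), DMAP (10 mol %), CH2Cl2, 0 °C to rt, 16 h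
Reagents that add atoms: tert-butanol, CC(C)(C)O
Why: DMAP-catalysed acylation through the acylpyridinium ion esterifies the hindered alcohol, and the tert-butyl ester is chosen because its lithium enolate does not self-condense and the group later leaves under acid.

Step 4
Reactants: 6 tert-butyl decanoate (2.3 equiv); 4 methyl 5-decylnicotinate (1.0 equiv)
Product: 9 racemic tert-butyl 2-(5-decylnicotinoyl)decanoate, via lithium enolate of tert-butyl decanoate 7 (not isolated), via lithium salt of the β-keto ester 8 (not isolated)
Conditions: LDA (commercial 2.0 M solution, 2.2 equiv), THF, −78 °C, 45 min; then 4 in THF, −78 to 0 °C, 2 h; AcOH quench at −20 °C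
Reagents that add atoms: none
Why: In this crossed Claisen condensation the fully preformed enolate 7 acylates at carbon on the only electrophilic, non-enolisable and pyridine-activated ester, the second equivalent of enolate drives the reaction by deprotonating the product to chelate 8, and the new α-stereocentre is racemic and irrelevant.

Step 5
Reactants: 9 racemic tert-butyl 2-(5-decylnicotinoyl)decanoate
Product: 11 1-(5-decylpyridin-3-yl)decan-1-one, via β-keto acid 10 (not isolated)
Conditions: TFA/CH2Cl2 1:2, rt, 3 h; concentrate; toluene, 90 °C, 1 h; aq NaHCO3 work-up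
Reagents that add atoms: none
Why: Acidolysis of the tert-butyl ester (loss of the tert-butyl cation as isobutene) gives the β-keto acid, which undergoes thermal decarboxylation through the cyclic six-membered transition state, and this turns the only stereocentre into the CH2 of the achiral ketone.

## Compound list
1 | methyl 5-bromonicotinate | COC(=O)c1cncc(Br)c1 | starting material
2 | 1-decyne | C#CCCCCCCCC | starting material
3 | methyl 5-(dec-1-yn-1-yl)nicotinate | CCCCCCCCC#Cc1cncc(C(=O)OC)c1 | intermediate
4 | methyl 5-decylnicotinate | CCCCCCCCCCc1cncc(C(=O)OC)c1 | intermediate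
5 | decanoyl chloride | CCCCCCCCCC(=O)Cl | starting material
6 | tert-butyl decanoate | CCCCCCCCCC(=O)OC(C)(C)C | intermediate
7 | lithium enolate of tert-butyl decanoate (formed in situ) | CCCCCCCCC=C([O-])OC(C)(C)C.[Li+] | intermediate
8 | lithium salt (chelated enolate) of β-keto ester 9 (formed in situ) | CCCCCCCCCCc1cncc(C([O-])=C(CCCCCCCC)C(=O)OC(C)(C)C)c1.[Li+] | intermediate
9 | tert-butyl 2-(5-decylnicotinoyl)decanoate (racemic) | CCCCCCCCCCc1cncc(C(=O)C(CCCCCCCC)C(=O)OC(C)(C)C)c1 | intermediate
10 | 2-(5-decylnicotinoyl)decanoic acid (racemic, formed in situ) | CCCCCCCCCCc1cncc(C(=O)C(CCCCCCCC)C(=O)O)c1 | intermediate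
11 | 1-(5-decylpyridin-3-yl)decan-1-one (CNP0402297.0, achiral) | CCCCCCCCCCc1cncc(C(=O)CCCCCCCCC)c1 | target

## Step count
- Total steps: 5.
- Longest linear sequence: 4 (steps 1, 2, 4, 5). Step 3 is a one-step side branch.

## Steps most likely to fail, with fallbacks

**Highest risk: step 4.**
- The α-branched enolate may acylate the methyl ester sluggishly, and proton transfer to the product consumes enolate.
- The fallback sets out from 4 and comes back at 9. It replaces the ester acceptor with an aldehyde, so C–C bond formation is fast and no acidic product quenches the nucleophile.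
- Compound 4 is reduced with DIBAL-H (3 equiv, CH2Cl2, −78 to 0 °C) to (5-decylpyridin-3-yl)methanol F1.
- This is oxidised with activated MnO2 (CH2Cl2, rt) to 5-decylpyridine-3-carbaldehyde F2.
- Enolate 7 (1.2 equiv, from 6 and LDA, THF, −78 °C) is added in an aldol addition. This gives tert-butyl 2-[(5-decylpyridin-3-yl)(hydroxy)methyl]decanoate F3 as an inconsequential syn/anti mixture.
- Dess–Martin periodinane (CH2Cl2, NaHCO3, rt) oxidises the carbinol to β-keto ester 9.

**Second risk: step 1.**
- Glaser dimerisation of 2 or slow coupling may occur because the pyridine nitrogen binds Cu and Pd.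
- The fallback sets out from 1 and comes back at 4, so the alkyne stage and step 2 are bypassed.
- 1-Decene (C=CCCCCCCCC, commercial) is hydroborated with 9-BBN-H (THF, rt) to 9-decyl-9-borabicyclo[3.3.1]nonane F4.
- This is used directly in a B-alkyl Suzuki–Miyaura coupling with 1 (Pd(dppf)Cl2 5 mol %, K3PO4, THF/DMF with a little water, 60 °C). The coupling delivers methyl 5-decylnicotinate 4.

**Third risk: step 2.**
- The pyridine or trace copper may poison the catalyst so that the reaction stalls at the alkene. Forcing conditions may cause partial ring reduction.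
- The fallback sets out from 3 and comes back at 4. It is metal-free, so neither poisoning nor ring hydrogenation can occur.
- Diimide is generated in situ from excess p-toluenesulfonyl hydrazide and NaOAc (DME/H2O, reflux, portionwise addition).
- It reduces 3 by concerted syn hydrogen transfer, first to methyl 5-[(Z)-dec-1-en-1-yl]nicotinate F5 and then on to 4.

## Further compounds
F1 | step 4 | (5-decylpyridin-3-yl)methanol | CCCCCCCCCCc1cncc(CO)c1
F2 | step 4 | 5-decylpyridine-3-carbaldehyde | CCCCCCCCCCc1cncc(C=O)c1
F3 | step 4 | tert-butyl 2-[(5-decylpyridin-3-yl)(hydroxy)methyl]decanoate (racemic syn/anti mixture) | CCCCCCCCCCc1cncc(C(O)C(CCCCCCCC)C(=O)OC(C)(C)C)c1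
F4 | step 1 | 9-decyl-9-borabicyclo[3.3.1]nonane | CCCCCCCCCCB1C2CCCC1CCC2
F5 | step 2 | methyl 5-[(Z)-dec-1-en-1-yl]nicotinate | CCCCCCCC/C=C\c1cncc(C(=O)OC)c1
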